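**Retrosynthetic overview**
- The target is the threo-(7R,8R) 8-O-4' neolignan. The last disconnection is one global hydride reduction of a triester (C9 methyl ester, ring B cinnamate, ring A pivalate).
- The C8–O–aryl (ring B) bond comes from nickel-electrocatalytic O-arylation of the α-hydroxyl of a threo 2,3-dihydroxy ester with a 4-bromo-3,5-dimethoxycinnamate. The C8–O bond is never broken.
- The C7–aryl (ring A) bond comes from iridium/nickel photoredox decarboxylative arylation of the D-tartrate acetonide half-ester. The bought C8 centre steers the aryl group trans and so sets C7.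
- No ring is built. Rings A and B are bought as bromoarenes. The dioxolane is bought with the tartrate, serves as a stereo-template, and is removed once the C7–aryl bond is in place.

Assumption: the SMILES is read as (7R,8R), threo, with an E alkene (C7 benzylic, C8 ether carbon, C9 CH2OH; ring A = 4-hydroxy-3,5-dimethoxyphenyl, ring B = sinapyl alcohol ring). The three starting materials are taken as catalogue compounds.

**Step 1**
Reactants: 1 dimethyl (4S,5S)-2,2-dimethyl-1,3-dioxolane-4,5-dicarboxylate (dimethyl 2,3-O-isopropylidene-D-tartrate)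
Product: 2 potassium (4S,5S)-5-(methoxycarbonyl)-2,2-dimethyl-1,3-dioxolane-4-carboxylate
Conditions: KOH (1.0 equiv), MeOH, 0 °C to rt; evaporate, triturate with Et2O, dry
Reagents that add atoms: potassium hydroxide, [K+].[OH-]
Why: Ester monosaponification: both esters of the C2-symmetric diester are equivalent, one equivalent of KOH stops at the half-ester because the carboxylate formed is far less electrophilic, and cold methanolic hydroxide does not enolise the trans-dioxolane, so both bought stereocentres stay (4S,5S).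

**Step 2**
Reactants: 3 4-bromo-2,6-dimethoxyphenol
Product: 4 4-bromo-2,6-dimethoxyphenyl pivalate
Conditions: PivCl (1.2 equiv), Et3N (1.5 equiv), DMAP (5 mol %), CH2Cl2, 0 °C to rt
Reagents that add atoms: pivaloyl chloride, CC(C)(C)C(=O)Cl
Why: DMAP-catalysed O-acylation; the pivalate keeps the phenol from quenching the photocatalyst, makes the bromoarene less electron-rich for oxidative addition, resists carbonate bases behind its two ortho methoxy groups, and comes off for free in the last hydride step.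

**Step 3**
Reactants: 2 potassium (4S,5S)-5-(methoxycarbonyl)-2,2-dimethyl-1,3-dioxolane-4-carboxylate; 4 4-bromo-2,6-dimethoxyphenyl pivalate
Product: 6 methyl (4S,5R)-5-[3,5-dimethoxy-4-(pivaloyloxy)phenyl]-2,2-dimethyl-1,3-dioxolane-4-carboxylate, via dioxolan-4-yl radical 5 (not isolated)
Conditions: 2 (1.5 equiv), 4 (1.0 equiv), Ir[dF(CF3)ppy]2(dtbbpy)PF6 (1 mol %), NiCl2·glyme (10 mol %), dtbbpy (15 mol %), degassed DMF, 450 nm LEDs, 25 °C, 24 h
Reagents that add atoms: none
Why: Metallaphotoredox decarboxylative arylation: the excited iridium photocatalyst oxidises the α-alkoxy carboxylate, loss of CO2 gives the nucleophilic radical 5 in which C7 is planar, and the aryl-nickel species captures and couples it on the ring face opposite the C8 ester, so the centre bought with D-tartrate sets C7 as R in the trans-dioxolane (threo; trans:cis of 10:1 or better expected, minor isomer removed by chromatography).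

**Step 4**
Reactants: 6 methyl (4S,5R)-5-[3,5-dimethoxy-4-(pivaloyloxy)phenyl]-2,2-dimethyl-1,3-dioxolane-4-carboxylate
Product: 7 methyl (2S,3R)-3-[3,5-dimethoxy-4-(pivaloyloxy)phenyl]-2,3-dihydroxypropanoate
Conditions: TFA–H2O (9:1), CH2Cl2, 0 °C to rt
Reagents that add atoms: none
Why: Acid-catalysed acetal hydrolysis cleaves only the bonds to the ketal carbon, and a benzylic cation at C7 is disfavoured by the para acyloxy group and the neighbouring ester-bearing carbon, so the threo diol is released without epimerisation while the methyl ester and pivalate survive.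

**Step 5**
Reactants: 8 4-bromo-3,5-dimethoxybenzaldehyde
Product: 9 methyl (E)-3-(4-bromo-3,5-dimethoxyphenyl)prop-2-enoate
Conditions: Ph3P=CHCO2Me (1.2 equiv), toluene, 80 °C; recrystallise
Reagents that add atoms: methyl (triphenylphosphoranylidene)acetate, COC(=O)C=P(c1ccccc1)(c1ccccc1)c1ccccc1
Why: Wittig olefination with a stabilised ylide gives the E-cinnamate (E:Z above 20:1, upgraded by crystallisation) under neutral conditions that leave the aryl bromide untouched.

**Step 6**
Reactants: 7 methyl (2S,3R)-3-[3,5-dimethoxy-4-(pivaloyloxy)phenyl]-2,3-dihydroxypropanoate; 9 methyl (E)-3-(4-bromo-3,5-dimethoxyphenyl)prop-2-enoate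
Product: 10 methyl (2S,3R)-2-{2,6-dimethoxy-4-[(E)-3-methoxy-3-oxoprop-1-en-1-yl]phenoxy}-3-[3,5-dimethoxy-4-(pivaloyloxy)phenyl]-3-hydroxypropanoate
Conditions: 7 (1.0 equiv), 9 (1.5 equiv), NiBr2·glyme (10 mol %), dtbbpy (12 mol %), K2CO3 (2 equiv, ground), 3 Å MS, nBu4NBF4 (0.1 M), DMA, undivided cell, RVC anode, Ni-foam cathode, 4 mA (about 3 F/mol), 25 °C
Reagents that add atoms: none
Why: Proposed new method: site-selective nickel-electrocatalytic O-arylation of a diol by a di-ortho-substituted bromoarene; cathodic reduction gives low-valent nickel that inserts into the C–Br bond of 9 (activated by the para acrylate), the more acidic α-hydroxyl of 7 (acidified by the ester and able to bind nickel as a five-membered alkoxide/carbonyl chelate, the same bias that makes sulfonylation of syn-2,3-dihydroxy esters α-selective) replaces bromide with the help of K2CO3, and anodic oxidation to trivalent nickel triggers C–O reductive elimination, which the two ortho methoxy groups should speed up sterically and which outruns β-hydride elimination; only the O–H bond at C8 is broken, so C7 and C8 keep their configuration, and with no triplet sensitiser present the alkene stays E; the closest known reaction type is the nickel-catalysed electrochemical or photoredox etherification of unhindered aryl bromides with an excess of simple mono-alcohols.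

**Step 7**
Reactants: 10 methyl (2S,3R)-2-{2,6-dimethoxy-4-[(E)-3-methoxy-3-oxoprop-1-en-1-yl]phenoxy}-3-[3,5-dimethoxy-4-(pivaloyloxy)phenyl]-3-hydroxypropanoate
Product: 11 (1R,2R)-1-(4-hydroxy-3,5-dimethoxyphenyl)-2-{4-[(E)-3-hydroxyprop-1-en-1-yl]-2,6-dimethoxyphenoxy}propane-1,3-diol
Conditions: iBu2AlH (DIBAL-H, 10 equiv), toluene–CH2Cl2, −78 °C to 0 °C; then H2O, filter, extract (EtOAc)
Reagents that add atoms: none
Why: Global ester reduction with DIBAL-H: in one operation the cinnamate is reduced 1,2 to the E-allylic alcohol, the C9 ester to the primary alcohol and the aryl pivalate to the free phenol plus neopentyl alcohol, and no bond to C7 or C8 is touched, so (7R,8R) is retained.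

**Compound list**
1 | dimethyl (4S,5S)-2,2-dimethyl-1,3-dioxolane-4,5-dicarboxylate | COC(=O)[C@H]1OC(C)(C)O[C@@H]1C(=O)OC | starting material
2 | potassium (4S,5S)-5-(methoxycarbonyl)-2,2-dimethyl-1,3-dioxolane-4-carboxylate | COC(=O)[C@H]1OC(C)(C)O[C@@H]1C(=O)[O-].[K+] | intermediate
3 | 4-bromo-2,6-dimethoxyphenol | COc1cc(Br)cc(OC)c1O | starting material
4 | 4-bromo-2,6-dimethoxyphenyl pivalate | COc1cc(Br)cc(OC)c1OC(=O)C(C)(C)C | intermediate
5 | (5S)-5-(methoxycarbonyl)-2,2-dimethyl-1,3-dioxolan-4-yl radical (not isolated) | COC(=O)[C@H]1OC(C)(C)O[CH]1 | intermediate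
6 | methyl (4S,5R)-5-[3,5-dimethoxy-4-(pivaloyloxy)phenyl]-2,2-dimethyl-1,3-dioxolane-4-carboxylate | COC(=O)[C@H]1OC(C)(C)O[C@@H]1c2cc(OC)c(OC(=O)C(C)(C)C)c(OC)c2 | intermediate
7 | methyl (2S,3R)-3-[3,5-dimethoxy-4-(pivaloyloxy)phenyl]-2,3-dihydroxypropanoate | COC(=O)[C@@H](O)[C@H](O)c1cc(OC)c(OC(=O)C(C)(C)C)c(OC)c1 | intermediate
8 | 4-bromo-3,5-dimethoxybenzaldehyde | COc1cc(C=O)cc(OC)c1Br | starting material
9 | methyl (E)-3-(4-bromo-3,5-dimethoxyphenyl)prop-2-enoate | COC(=O)/C=C/c1cc(OC)c(Br)c(OC)c1 | intermediate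
10 | methyl (2S,3R)-2-{2,6-dimethoxy-4-[(E)-3-methoxy-3-oxoprop-1-en-1-yl]phenoxy}-3-[3,5-dimethoxy-4-(pivaloyloxy)phenyl]-3-hydroxypropanoate | COC(=O)[C@@H](Oc1c(OC)cc(/C=C/C(=O)OC)cc1OC)[C@H](O)c2cc(OC)c(OC(=O)C(C)(C)C)c(OC)c2 | intermediate
11 | (1R,2R)-1-(4-hydroxy-3,5-dimethoxyphenyl)-2-{4-[(E)-3-hydroxyprop-1-en-1-yl]-2,6-dimethoxyphenoxy}propane-1,3-diol | COc1cc([C@@H](O)[C@@H](CO)Oc2c(OC)cc(/C=C/CO)cc2OC)cc(OC)c1O | target

**Step count**
Total steps: 7. Longest linear sequence: 5 (steps 1, 3, 4, 6, 7; 1 → 2 → 6 → 7 → 10 → 11).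

**Steps most likely to fail**

**1. Step 6 (the proposed new step).**
- Risks: slow oxidative addition or ligand exchange at the di-ortho-substituted aryl nickel, competing arylation at O7, and protodebromination of 9.
- The fallback uses known chemistry, sets out from bromide 4 and comes back at 11. It moves to the natural tartrate series and makes the ether by SN2 at C8 instead of at the arene.
- Dimethyl (4R,5R)-2,2-dimethyl-1,3-dioxolane-4,5-dicarboxylate F1 (bought) is carried through the chemistry of steps 1, 3 and 4.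
- KOH gives potassium (4R,5R)-5-(methoxycarbonyl)-2,2-dimethyl-1,3-dioxolane-4-carboxylate F2.
- The iridium/nickel arylation with 4 runs through the (5R)-5-(methoxycarbonyl)-2,2-dimethyl-1,3-dioxolan-4-yl radical F3. It gives methyl (4R,5S)-5-[3,5-dimethoxy-4-(pivaloyloxy)phenyl]-2,2-dimethyl-1,3-dioxolane-4-carboxylate F4.
- TFA–H2O then gives methyl (2R,3S)-3-[3,5-dimethoxy-4-(pivaloyloxy)phenyl]-2,3-dihydroxypropanoate F5.
- A Mitsunobu reaction with benzoic acid (PPh3, diisopropyl azodicarboxylate, THF, 0 °C) takes only the β-hydroxyl of syn-2,3-dihydroxy esters. It inverts C7 and masks it as methyl (2R,3R)-3-(benzoyloxy)-3-[3,5-dimethoxy-4-(pivaloyloxy)phenyl]-2-hydroxypropanoate F6.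
- A second Mitsunobu reaction at the remaining α-hydroxy ester with methyl (E)-3-(4-hydroxy-3,5-dimethoxyphenyl)prop-2-enoate F7 (methyl sinapate, bought) inverts C8.
- The product is methyl (2S,3R)-3-(benzoyloxy)-2-{2,6-dimethoxy-4-[(E)-3-methoxy-3-oxoprop-1-en-1-yl]phenoxy}-3-[3,5-dimethoxy-4-(pivaloyloxy)phenyl]propanoate F8, the 7-O-benzoate of 10.
- iBu2AlH as in step 7 removes the benzoate together with the other esters and gives 11.

**2. Step 3.**
- Risks: sluggish oxidation of the ester-bearing carboxylate, protodecarboxylation, and low conversion of the bromoarene.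
- The fallback sets out from 2 and 4 and comes back at 6. It replaces oxidative photochemical activation by reductive thermal activation of an activated ester.
- Salt 2 is acidified (1 M HCl) to (4S,5S)-5-(methoxycarbonyl)-2,2-dimethyl-1,3-dioxolane-4-carboxylic acid F9.
- F9 is esterified with N-hydroxyphthalimide (N,N'-diisopropylcarbodiimide, DMAP cat., CH2Cl2) to 4-(1,3-dioxoisoindolin-2-yl) 5-methyl (4S,5S)-2,2-dimethyl-1,3-dioxolane-4,5-dicarboxylate F10.
- F10 is coupled in the dark with [3,5-dimethoxy-4-(pivaloyloxy)phenyl]zinc chloride F11 (from 4 with Mg, LiCl, ZnCl2, THF). The catalyst is NiCl2·glyme/dtbbpy (20/40 mol %) in THF–DMF at 25 °C.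
- This is a nickel-catalysed decarboxylative Negishi-type arylation. The same radical 5 is formed and the same trans outcome applies.

**3. Step 7.**
- Risks: incomplete cleavage of the hindered pivalate, loss of the 7-hydroxyl through a quinone-methide pathway once the phenolate is unmasked next to an aluminium alkoxide, and poor recovery of the polar tetraol from aluminium salts.
- The fallback sets out from 10 and comes back at 11. It splits the job into chemoselective stages with C7 and C9 tied up.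
- NaBH4 in THF–H2O (3:1, rt) performs a hydroxyl-assisted reduction of the activated α-aryloxy ester only. It gives methyl (E)-3-[4-({(1R,2R)-1-[3,5-dimethoxy-4-(pivaloyloxy)phenyl]-1,3-dihydroxypropan-2-yl}oxy)-3,5-dimethoxyphenyl]prop-2-enoate F12.
- 2,2-Dimethoxypropane/PPTS closes methyl (E)-3-[4-({(4R,5R)-4-[3,5-dimethoxy-4-(pivaloyloxy)phenyl]-2,2-dimethyl-1,3-dioxan-5-yl}oxy)-3,5-dimethoxyphenyl]prop-2-enoate F13.
- iBu2AlH (6 equiv, −78 to 0 °C) gives 4-[(4R,5R)-5-{4-[(E)-3-hydroxyprop-1-en-1-yl]-2,6-dimethoxyphenoxy}-2,2-dimethyl-1,3-dioxan-4-yl]-2,6-dimethoxyphenol F14.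
- AcOH–H2O (4:1, rt) releases 11.

**Further compounds**
F1 | step 6 | dimethyl (4R,5R)-2,2-dimethyl-1,3-dioxolane-4,5-dicarboxylate (bought) | COC(=O)[C@@H]1OC(C)(C)O[C@H]1C(=O)OC
F2 | step 6 | potassium (4R,5R)-5-(methoxycarbonyl)-2,2-dimethyl-1,3-dioxolane-4-carboxylate | COC(=O)[C@@H]1OC(C)(C)O[C@H]1C(=O)[O-].[K+]
F3 | step 6 | (5R)-5-(methoxycarbonyl)-2,2-dimethyl-1,3-dioxolan-4-yl radical (not isolated) | COC(=O)[C@@H]1OC(C)(C)O[CH]1
F4 | step 6 | methyl (4R,5S)-5-[3,5-dimethoxy-4-(pivaloyloxy)phenyl]-2,2-dimethyl-1,3-dioxolane-4-carboxylate | COC(=O)[C@@H]1OC(C)(C)O[C@H]1c2cc(OC)c(OC(=O)C(C)(C)C)c(OC)c2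
F5 | step 6 | methyl (2R,3S)-3-[3,5-dimethoxy-4-(pivaloyloxy)phenyl]-2,3-dihydroxypropanoate | COC(=O)[C@H](O)[C@@H](O)c1cc(OC)c(OC(=O)C(C)(C)C)c(OC)c1
F6 | step 6 | methyl (2R,3R)-3-(benzoyloxy)-3-[3,5-dimethoxy-4-(pivaloyloxy)phenyl]-2-hydroxypropanoate | COC(=O)[C@H](O)[C@H](OC(=O)c1ccccc1)c2cc(OC)c(OC(=O)C(C)(C)C)c(OC)c2
F7 | step 6 | methyl (E)-3-(4-hydroxy-3,5-dimethoxyphenyl)prop-2-enoate (methyl sinapate, bought) | COC(=O)/C=C/c1cc(OC)c(O)c(OC)c1
F8 | step 6 | methyl (2S,3R)-3-(benzoyloxy)-2-{2,6-dimethoxy-4-[(E)-3-methoxy-3-oxoprop-1-en-1-yl]phenoxy}-3-[3,5-dimethoxy-4-(pivaloyloxy)phenyl]propanoate | COC(=O)[C@@H](Oc1c(OC)cc(/C=C/C(=O)OC)cc1OC)[C@H](OC(=O)c2ccccc2)c3cc(OC)c(OC(=O)C(C)(C)C)c(OC)c3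
F9 | step 3 | (4S,5S)-5-(methoxycarbonyl)-2,2-dimethyl-1,3-dioxolane-4-carboxylic acid | COC(=O)[C@H]1OC(C)(C)O[C@@H]1C(=O)O
F10 | step 3 | 4-(1,3-dioxoisoindolin-2-yl) 5-methyl (4S,5S)-2,2-dimethyl-1,3-dioxolane-4,5-dicarboxylate | COC(=O)[C@H]1OC(C)(C)O[C@@H]1C(=O)ON2C(=O)c3ccccc3C2=O
F11 | step 3 | [3,5-dimethoxy-4-(pivaloyloxy)phenyl]zinc chloride | CC(C)(C)C(=O)Oc1c(OC)cc([Zn]Cl)cc1OC
F12 | step 7 | methyl (E)-3-[4-({(1R,2R)-1-[3,5-dimethoxy-4-(pivaloyloxy)phenyl]-1,3-dihydroxypropan-2-yl}oxy)-3,5-dimethoxyphenyl]prop-2-enoate | OC[C@@H](Oc1c(OC)cc(/C=C/C(=O)OC)cc1OC)[C@H](O)c2cc(OC)c(OC(=O)C(C)(C)C)c(OC)c2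
F13 | step 7 | methyl (E)-3-[4-({(4R,5R)-4-[3,5-dimethoxy-4-(pivaloyloxy)phenyl]-2,2-dimethyl-1,3-dioxan-5-yl}oxy)-3,5-dimethoxyphenyl]prop-2-enoate | CC1(C)OC[C@@H](Oc2c(OC)cc(/C=C/C(=O)OC)cc2OC)[C@@H](c3cc(OC)c(OC(=O)C(C)(C)C)c(OC)c3)O1
F14 | step 7 | 4-[(4R,5R)-5-{4-[(E)-3-hydroxyprop-1-en-1-yl]-2,6-dimethoxyphenoxy}-2,2-dimethyl-1,3-dioxan-4-yl]-2,6-dimethoxyphenol | CC1(C)OC[C@@H](Oc2c(OC)cc(/C=C/CO)cc2OC)[C@@H](c3cc(OC)c(O)c(OC)c3)O1
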